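**Retrosynthetic overview**
1. The last C–C bond is C2′–C3′ of the side chain, made by an sp3–sp2 Negishi coupling of a chromene 2-(2-iodoethyl) fragment with an E alkenyl iodide; the latter comes from dihydro-β-ionone by alkyne carboalumination, so the cyclohexene ring is bought.
2. The C3=C4 alkene and the C1′–C2′ arm are traced back to a chroman-4-ol with a C2 acetaldehyde arm, held as a bridged lactol (a temporary ring, with C4 and C2′ one oxidation level up; both are removed in steps 3–5).
3. Key disconnection: the pyran ring is closed at O1–C2 by a catalyst-controlled oxa-Michael addition inside an amine-catalysed domino (vinylogous aldol C3–C4, then O1–C2, then lactol) that joins a salicylaldehyde with prenal and sets the only stereocentre.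
4. Enabling feature: C2 carries O1 and a methyl and lies 1,3 to C2′ (O1–C2–C1′–C2′). C2′, C1′, C2, C3 and the C2 methyl are therefore the five carbons of prenal, with C2 the β-carbon of its iminium ion, while C4 (benzylic carbon of the pyran ring, ortho to O1 on the benzene ring) is the aldehyde carbon of a salicylaldehyde.
5. Ring order: benzene ring (bought), then pyran ring and temporary lactol ring (both in step 2), lactol ring opened in step 3; the cyclohexene ring is attached in step 8.

Key step: step 2

Assumption: the sense of induction in step 2 is taken from the known diarylprolinol silyl ether catalysed domino of salicylaldehydes with β-methyl enals, which predicts the target configuration at C2 for the (R)-catalyst; if the first run shows the opposite sense, the (S)-catalyst is used and nothing else changes.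

**Step 1**
Reactants: 1 2,5-dihydroxybenzaldehyde
Product: 2 2-hydroxy-5-[(triisopropylsilyl)oxy]benzaldehyde
Conditions: TIPSCl (1.05 equiv), imidazole (2 equiv), DMF, 0 °C
Reagents that add atoms: triisopropylsilyl chloride, CC(C)[Si](Cl)(C(C)C)C(C)C
Why: Phenol silylation with a silyl chloride and imidazole should occur only at the 5-hydroxyl, because the 2-hydroxyl is tied into a hydrogen bond with the ortho aldehyde and is more hindered; no stereocentre is formed.

**Step 2**
Reactants: 2 2-hydroxy-5-[(triisopropylsilyl)oxy]benzaldehyde; 3 3-methylbut-2-enal (prenal)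
Product: 6 bridged lactol (2R,6R)-2-methyl-8-[(triisopropylsilyl)oxy]-3,4-dihydro-2H,6H-2,6-methano-1,5-benzodioxocin-4-ol, via aldol adduct 4 (not isolated), via hydroxy aldehyde 5 (not isolated)
Conditions: (R)-2-{bis[3,5-bis(trifluoromethyl)phenyl][(triethylsilyl)oxy]methyl}pyrrolidine (20 mol %), PhCO2H (20 mol %), 3 (1.5 equiv, added slowly), toluene, 23 °C
Reagents that add atoms: none
Why: The amine turns prenal 3 into its cross-conjugated dienamine, whose terminal CH2 adds to the aldehyde of 2 (vinylogous aldol, C3–C4) to give the iminium ion of 4; phenol O1 then adds to the fully substituted β-carbon C2 of that iminium ion (oxa-Michael, O1–C2), and after hydrolysis to 5 the C4 hydroxyl closes onto the freed aldehyde to give lactol 6. The closest known reaction type is the diarylprolinol silyl ether catalysed domino aldol/oxa-Michael/hemiacetalisation of salicylaldehydes with (E)-β-methyl-β-alkyl enals, which sets the quaternary C2 of 2-methyl-2-alkylchromans; prenal is simply the smallest member of that enal class. Both rings close 6-exo-trig: O1 onto C2 of the C1′=C2 iminium double bond for the pyran ring, and the C4 oxygen onto the C2′ carbonyl for the temporary lactol ring. C2 is controlled by the catalyst, and the (R)-catalyst is predicted to give the C2 configuration of the target; C4 (erased in step 4) is tied to C2 because only the epimer with the C4 oxygen cis to the C2 acetaldehyde arm can lactolise, the other one staying open to retro-aldol recycling, and the lactol carbon forms as an inconsequential anomer mixture. The step needs γ- over α-reaction of the dienamine and crossed over self-condensation of 3, which are secured by the non-enolisable ortho-hydroxy aldehyde 2 (kept in excess over the standing concentration of 3) and by the hindered β,β-disubstituted iminium ion of 3, which loses a γ-proton faster than it accepts an oxygen nucleophile. It also needs kinetic control at C2, which the lactol secures by masking the aldehyde that a retro-oxa-Michael would require.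

**Step 3**
Reactants: 6 bridged lactol
Product: 7 (2S,4R)-2-(2-hydroxyethyl)-2-methyl-6-[(triisopropylsilyl)oxy]-3,4-dihydro-2H-chromen-4-ol
Conditions: NaBH4, MeOH/THF, 0 °C
Reagents that add atoms: none
Why: Sodium borohydride reduction of the lactol through its open hydroxy aldehyde form should give the primary alcohol without touching the C2–O1 bond, the benzylic alcohol or the aryl silyl ether, so C2 is carried through unchanged.

**Step 4**
Reactants: 7 (2S,4R)-diol
Product: 9 2-{(2S)-2-methyl-6-[(triisopropylsilyl)oxy]-2H-chromen-2-yl}ethyl methanesulfonate, via bis-mesylate 8 (not isolated)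
Conditions: MsCl (2.4 equiv), Et3N (4 equiv), CH2Cl2, −20→0 °C; then DBU (2 equiv), 0→23 °C
Reagents that add atoms: methanesulfonyl chloride, CS(=O)(=O)Cl
Why: Sulfonylation of both hydroxyls followed by base-induced elimination: the benzylic C4 mesylate, activated by the ortho ring oxygen O1, should ionise and lose the C3 proton (E1/E2 elimination) to give the 2H-chromene while the primary mesylate stays, and from here on the chromenes are kept below 60 °C and away from light so that a retro-oxa-6π ring opening cannot racemise C2.

**Step 5**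
Reactants: 9 chromene mesylate
Product: 10 (2S)-2-(2-iodoethyl)-2-methyl-6-[(triisopropylsilyl)oxy]-2H-chromene
Conditions: NaI (5 equiv), NaHCO3, acetone, 56 °C, dark
Reagents that add atoms: sodium iodide, [Na+].[I-]
Why: Finkelstein exchange (SN2) at the unhindered primary mesylate should give the iodide without affecting the chromene or the silyl ether.

**Step 6**
Reactants: 11 dihydro-β-ionone [4-(2,6,6-trimethylcyclohex-1-en-1-yl)butan-2-one]
Product: 13 2-(but-3-yn-1-yl)-1,3,3-trimethylcyclohex-1-ene, via enol phosphate 12 (not isolated)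
Conditions: LDA (1.05 equiv), THF, −78 °C; ClP(O)(OEt)2, −78→23 °C; LDA (2.3 equiv), −78→23 °C; then H2O
Reagents that add atoms: none
Why: Methyl ketone to terminal alkyne conversion by way of the kinetic enol phosphate (the methyl side is deprotonated by LDA at −78 °C) and E2 elimination with further LDA; the tetrasubstituted ring alkene is inert and no stereocentre is involved.

**Step 7**
Reactants: 13 2-(but-3-yn-1-yl)-1,3,3-trimethylcyclohex-1-ene
Product: 15 2-[(3E)-4-iodo-3-methylbut-3-en-1-yl]-1,3,3-trimethylcyclohex-1-ene, via alkenylalane 14 (not isolated)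
Conditions: Me3Al (2 equiv), Cp2ZrCl2 (0.25 equiv), CH2Cl2, 0→23 °C; then I2, THF, −30→0 °C
Reagents that add atoms: trimethylaluminium, C[Al](C)C; iodine, I-I
Why: Zirconocene-catalysed carboalumination (Negishi methylalumination) adds methyl and aluminium syn across the terminal alkyne with methyl on the internal carbon, and iodinolysis of the alkenyl–aluminium bond with retention should give the E trisubstituted alkenyl iodide, which fixes the side-chain alkene geometry of the target.

**Step 8**
Reactants: 10 (2S)-2-(2-iodoethyl)chromene; 15 E alkenyl iodide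
Product: 17 triisopropyl({(2S)-2-methyl-2-[(3E)-4-methyl-6-(2,6,6-trimethylcyclohex-1-en-1-yl)hex-3-en-1-yl]-2H-chromen-6-yl}oxy)silane, via alkylzinc iodide 16 (not isolated)
Conditions: 10, Zn dust (activated), LiCl, THF, 40 °C; then 15, Pd(PPh3)4 (5 mol %), THF, 23→50 °C, dark
Reagents that add atoms: none
Why: Negishi sp3–sp2 cross-coupling: zinc insertion into the primary iodide gives an alkylzinc iodide whose ring oxygen sits on the γ-carbon (no β-elimination), and coupling with the alkenyl iodide under zerovalent palladium should proceed with retention of the E geometry and without touching C2 or the ring alkenes.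

**Step 9**
Reactants: 17 silyl ether of the target
Product: 18 (2S)-2-methyl-2-[(3E)-4-methyl-6-(2,6,6-trimethylcyclohex-1-en-1-yl)hex-3-en-1-yl]-2H-chromen-6-ol
Conditions: TBAF (1.2 equiv), AcOH (1.2 equiv), THF, 0 °C, argon, dark
Reagents that add atoms: none
Why: Fluoride-mediated cleavage of the aryl silyl ether, buffered with acetic acid so that the oxidation-prone phenoxide is never exposed, should release the target with C2 and both side-chain alkenes unchanged.

**Compound list**
1 | 2,5-dihydroxybenzaldehyde | O=Cc1cc(O)ccc1O | starting material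
2 | 2-hydroxy-5-[(triisopropylsilyl)oxy]benzaldehyde | O=Cc1cc(O[Si](C(C)C)(C(C)C)C(C)C)ccc1O | intermediate
3 | 3-methylbut-2-enal (prenal) | CC(C)=CC=O | starting material
4 | (2E,5R)-5-hydroxy-5-{2-hydroxy-5-[(triisopropylsilyl)oxy]phenyl}-3-methylpent-2-enal (carried as its iminium ion with the catalyst; not isolated) | O=C/C=C(C)/C[C@@H](O)c1cc(O[Si](C(C)C)(C(C)C)C(C)C)ccc1O | intermediate
5 | 2-{(2R,4R)-4-hydroxy-2-methyl-6-[(triisopropylsilyl)oxy]-3,4-dihydro-2H-chromen-2-yl}acetaldehyde (same spatial arrangement at C2 as the target; the descriptor differs only through the priority rules; not isolated) | O=CC[C@@]1(C)C[C@@H](O)c2cc(O[Si](C(C)C)(C(C)C)C(C)C)ccc2O1 | intermediate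
6 | (2R,6R)-2-methyl-8-[(triisopropylsilyl)oxy]-3,4-dihydro-2H,6H-2,6-methano-1,5-benzodioxocin-4-ol (bridged lactol between the C4 oxygen and the C2 acetaldehyde arm of 5; anomer mixture at the lactol carbon) | OC1C[C@@]2(C)C[C@@H](O1)c3cc(O[Si](C(C)C)(C(C)C)C(C)C)ccc3O2 | intermediate
7 | (2S,4R)-2-(2-hydroxyethyl)-2-methyl-6-[(triisopropylsilyl)oxy]-3,4-dihydro-2H-chromen-4-ol | OCC[C@@]1(C)C[C@@H](O)c2cc(O[Si](C(C)C)(C(C)C)C(C)C)ccc2O1 | intermediate
8 | 2-{(2S,4R)-4-[(methanesulfonyl)oxy]-2-methyl-6-[(triisopropylsilyl)oxy]-3,4-dihydro-2H-chromen-2-yl}ethyl methanesulfonate (not isolated) | CS(=O)(=O)OCC[C@@]1(C)C[C@@H](OS(C)(=O)=O)c2cc(O[Si](C(C)C)(C(C)C)C(C)C)ccc2O1 | intermediate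
9 | 2-{(2S)-2-methyl-6-[(triisopropylsilyl)oxy]-2H-chromen-2-yl}ethyl methanesulfonate | CS(=O)(=O)OCC[C@@]1(C)C=Cc2cc(O[Si](C(C)C)(C(C)C)C(C)C)ccc2O1 | intermediate
10 | (2S)-2-(2-iodoethyl)-2-methyl-6-[(triisopropylsilyl)oxy]-2H-chromene | ICC[C@@]1(C)C=Cc2cc(O[Si](C(C)C)(C(C)C)C(C)C)ccc2O1 | intermediate
11 | 4-(2,6,6-trimethylcyclohex-1-en-1-yl)butan-2-one (dihydro-β-ionone) | CC(=O)CCC1=C(C)CCCC1(C)C | starting material
12 | diethyl 5-(2,6,6-trimethylcyclohex-1-en-1-yl)pent-1-en-2-yl phosphate (not isolated) | C=C(CCC1=C(C)CCCC1(C)C)OP(=O)(OCC)OCC | intermediate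
13 | 2-(but-3-yn-1-yl)-1,3,3-trimethylcyclohex-1-ene | C#CCCC1=C(C)CCCC1(C)C | intermediate
14 | dimethyl[(1E)-2-methyl-4-(2,6,6-trimethylcyclohex-1-en-1-yl)but-1-en-1-yl]alane (not isolated) | CC1=C(CC/C(C)=C/[Al](C)C)C(C)(C)CCC1 | intermediate
15 | 2-[(3E)-4-iodo-3-methylbut-3-en-1-yl]-1,3,3-trimethylcyclohex-1-ene | CC1=C(CC/C(C)=C/I)C(C)(C)CCC1 | intermediate
16 | (2-{(2S)-2-methyl-6-[(triisopropylsilyl)oxy]-2H-chromen-2-yl}ethyl)zinc iodide (not isolated) | I[Zn]CC[C@@]1(C)C=Cc2cc(O[Si](C(C)C)(C(C)C)C(C)C)ccc2O1 | intermediate
17 | triisopropyl({(2S)-2-methyl-2-[(3E)-4-methyl-6-(2,6,6-trimethylcyclohex-1-en-1-yl)hex-3-en-1-yl]-2H-chromen-6-yl}oxy)silane | CC1=C(CC/C(C)=C/CC[C@@]2(C)C=Cc3cc(O[Si](C(C)C)(C(C)C)C(C)C)ccc3O2)C(C)(C)CCC1 | intermediate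
18 | (2S)-2-methyl-2-[(3E)-4-methyl-6-(2,6,6-trimethylcyclohex-1-en-1-yl)hex-3-en-1-yl]-2H-chromen-6-ol | CC1=C(CC/C(C)=C/CC[C@@]2(C)C=Cc3cc(O)ccc3O2)C(C)(C)CCC1 | target

**Totals**
Total step count: 9. Longest linear sequence: 7 steps (steps 1–5, 8 and 9, from 1); the side branch (steps 6 and 7) joins in step 8.

**Steps most likely to fail, with fallbacks**

Step 2. The dienamine of prenal may react at its α-carbon or with a second molecule of prenal instead of undergoing the crossed vinylogous aldol. The oxa-Michael closure may also show poor facial selectivity (or proceed through the other iminium geometry), which would erode the enantiomeric purity at C2. The fallback sets out from 2 and comes back at 17, bypassing 6–10 and 16. Wittig reaction of 2 with Ph3P=CHC(O)CH3 in toluene should give the E enone (E)-4-{2-hydroxy-5-[(triisopropylsilyl)oxy]phenyl}but-3-en-2-one F1. 1,2-Addition of vinylmagnesium bromide (excess, CeCl3, THF, −78 °C) should give the racemic tertiary dienol F2. A chiral BINOL-derived N-triflylphosphoramide (toluene, −78 °C) ionises F2 to a planar hydroxyaryl pentadienyl cation paired with the chiral anion, which should close the same O1–C2 bond enantioconvergently to the (S)-2-methyl-2-vinyl chromene F3; the catalyst enantiomer is chosen to give S. 9-BBN should add only to the monosubstituted vinyl group to give the B-alkyl borane F4, and B-alkyl Suzuki–Miyaura coupling of F4 with 15 (Pd(dppf)Cl2, K3PO4, DMF/THF/H2O, 23 °C) returns to 17.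

Step 4. The C4 oxygen function may be captured instead of eliminated: intramolecular etherification between C4 and the primary oxygen function to a bridged cyclic ether, or chloride capture of the benzylic cation. The fallback sets out from 6 and comes back at 10; it expels the C4 oxygen before any primary leaving group exists. PPTS in toluene at 60 °C should open the lactol by ionisation at C4 and loss of the C3 proton to give the chromene aldehyde 2-{(2S)-2-methyl-6-[(triisopropylsilyl)oxy]-2H-chromen-2-yl}acetaldehyde F5. NaBH4 (MeOH, 0 °C) should give the primary alcohol F6, and iodination under Appel-type conditions (I2, PPh3, imidazole, CH2Cl2, 0 °C) gives 10.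

Step 8. Zinc insertion may be incomplete, the alkylzinc may be protonated before coupling, or β-hydride elimination at palladium after transmetalation may give a reduced or isomerised side chain. The fallback sets out from 10 and comes back at 17; it replaces the organozinc by an organoboron partner. Iodine–lithium exchange of 10 with t-BuLi in the presence of B-methoxy-9-BBN (Et2O/THF, −78 °C) should give the lithium B-alkyl-B-methoxy borinate F7 without a free alkyllithium accumulating. B-alkyl Suzuki–Miyaura coupling of F7 with 15 (Pd(dppf)Cl2, K3PO4 aq, DMF, 23 °C) gives 17.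

**Further compounds**
F1 | step 2 | (E)-4-{2-hydroxy-5-[(triisopropylsilyl)oxy]phenyl}but-3-en-2-one | CC(=O)/C=C/c1cc(O[Si](C(C)C)(C(C)C)C(C)C)ccc1O
F2 | step 2 | (1E)-1-{2-hydroxy-5-[(triisopropylsilyl)oxy]phenyl}-3-methylpenta-1,4-dien-3-ol (racemic) | C=CC(C)(O)/C=C/c1cc(O[Si](C(C)C)(C(C)C)C(C)C)ccc1O
F3 | step 2 | (2S)-2-ethenyl-2-methyl-6-[(triisopropylsilyl)oxy]-2H-chromene | C=C[C@@]1(C)C=Cc2cc(O[Si](C(C)C)(C(C)C)C(C)C)ccc2O1
F4 | step 2 | 9-(2-{(2S)-2-methyl-6-[(triisopropylsilyl)oxy]-2H-chromen-2-yl}ethyl)-9-borabicyclo[3.3.1]nonane | C1CCC2CCCC1B2CC[C@@]3(C)C=Cc4cc(O[Si](C(C)C)(C(C)C)C(C)C)ccc4O3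
F5 | step 4 | 2-{(2S)-2-methyl-6-[(triisopropylsilyl)oxy]-2H-chromen-2-yl}acetaldehyde | O=CC[C@@]1(C)C=Cc2cc(O[Si](C(C)C)(C(C)C)C(C)C)ccc2O1
F6 | step 4 | 2-{(2S)-2-methyl-6-[(triisopropylsilyl)oxy]-2H-chromen-2-yl}ethanol | OCC[C@@]1(C)C=Cc2cc(O[Si](C(C)C)(C(C)C)C(C)C)ccc2O1
F7 | step 8 | lithium 9-methoxy-9-(2-{(2S)-2-methyl-6-[(triisopropylsilyl)oxy]-2H-chromen-2-yl}ethyl)-9-boranuidabicyclo[3.3.1]nonane | [Li+].CO[B-]1(CC[C@@]2(C)C=Cc3cc(O[Si](C(C)C)(C(C)C)C(C)C)ccc3O2)C4CCCC1CCC4
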